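The numbers in the tables were computed from invented constants; the scatter is artificial.

Start from the slow part: once the substrate has gone, the target fades over minutes. What you want to know is how many fading times it lives through before you read it.

in all of them: substrate 2.2 M; gas phase 200 mM (held)

| flask | catalyst | remark | time |
|---|---|---|---|
| west | 160 mM | run made earlier |  |
| south-west | 660 mM | run made earlier |  |
| flask | 330 mM |  | 10 min |

| run | time / min | target / % | substrate / % |
|---|---|---|---|
| west | 2.50 | 72 | 5 |
| west | 5.00 | 55 | 0 |
| west | 8.00 | 32 | 0 |
| west | 10.0 | 25 | 0 |
| south-west | 1.33 | 84 | 8 |
| south-west | 4.00 | 58 | 0 |
| south-west | 6.00 | 40 | 0 |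
| south-west | 10.0 | 22 | 1 |

(each reading ± 1.5 percentage points)

- at the start none of the gas phase is in solution

- Thursday's: doubling the transfer coefficient of the gas phase, all else as stated
- Saturday's: doubling the amount of catalyst, all else as stated
- Monday's: doubling the saturation concentration of gas phase, all else as stated

- amount of target at 10 min, in percent of the substrate charged
- the change that raises the amount of target at 10 min, in percent of the substrate charged most ("none" if none brings more than 2 percentage points) (Thursday's / Saturday's / Monday's / none)
- amount of target at 10 min, in percent of the substrate charged, after Thursday's

From the late readings, the west run fades at 0.158 /min and the south-west run at 0.162 /min, with 4.12 times the catalyst. So take one first-order constant, 0.160 /min. Folded with the time it gives 1.60, and exp(−1.60) is 20.2 %, lower than both readings at 10 min.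

So go round again, since the target isn't all there at the start. Tracing each last reading back to the whole charge gives an induction time: 1.21 min for the west run and a shorter 0.628 min for the south-west run. Your 330 mM of catalyst sits near their geometric middle, 325 mM, so use the mean delay, 0.919 min. The survival number N, the fading times the target lives through after its delay, is then 1.45, and exp(−N) gives 23.5 %.

Is one number enough? The unused readings fall below their lines: 32 % against 34.3 % in the west run, and 40 % against 42.0 % in the south-west run, with a scatter of 1.5 percentage points. I keep it, with that doubt.

Saturday's flask has the south-west charge, which read 22 %. I expect Thursday's and Monday's to shorten the delay too; taking the south-west delay for Thursday's gives 22.4 %, less than 23.5 %. A shorter delay raises N, so I answer none.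

The forecast gives 23.5 %, 21.5 % after Thursday's, less than my 22.4 %, and none as the best change, placing this flask “between the two runs”.

The flask gives 23.4 %, 22.5 % after Thursday's and none as the best change; at 10.0 min the isomer of the product holds 41.3 % and the over-reaction product 34.4 %.

    gas phase ⇌ dissolved gas, rate k1*(csat - [dissolved gas]) (kL = 0.180 /s)
    substrate + dissolved gas + catalyst → catalyst + target (k = 1.10 /M²/s)
    2 substrate → homo dimer (k = 7.30 × 10⁻⁵ /M/s)
    target → over-reaction product (k = 0.00120 /s)
    target ⇌ isomer of the product (K = 12.0, k = 0.00150 /s)

Read at 6.0 min, the same flask has N cut to 0.811, which gives 44.4 % of target; it holds 43.1 %.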